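The route rests on cutting the C4–C4a bond of ring C. Ring A is locally symmetric about its C6···C8a axis: C6 bears the geranyl chain, its neighbours C5 and C7 both bear oxygen, and C8a, opposite C6, bears O1. An O1-aryl ether of 4-geranyl-3,5-bis(methoxymethoxy)phenol therefore offers two interchangeable carbons next to the ether oxygen, and acylation at either one creates C4a. One intramolecular Friedel–Crafts acylation of an (S)-3-aryl-3-aryloxypropanoic acid thus closes ring C, installs the C4 ketone and fixes the 6-geranyl pattern with no C6/C8 choice. The precursor carries MOM ethers on O5, O7 and O4'; its C2 stereocentre comes from asymmetric hydrogenation and Mitsunobu inversion.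

Key step: step 13

Remark (abbreviations): geranyl = (2E)-3,7-dimethylocta-2,6-dien-1-yl; MOM = methoxymethyl; flavanone numbering is used for rings A, B and C.
Remark (precursor design): O4' is carried as a MOM ether and not as an aryl ester, because an aryl ester would be lost in the LiBH4 and fluoride steps on the way to the acid; the two flanking methoxy groups twist O4' out of the ring plane, so this ether should not make the benzylic carbon unduly prone to ionise.
Remark (assumption): the (S)-BINAP ruthenium catalyst is taken to give the 3R hydroxy ester, following the usual facial sense of β-keto ester hydrogenation (R because aryl outranks CH2CO2Et); if the opposite sense were found, the enantiomeric ligand would be used.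

Step 1
Reactants: 1 phloroglucinol (benzene-1,3,5-triol)
Product: 2 3,5-bis(methoxymethoxy)phenol
Conditions: MOMCl (2.0 equiv), i-Pr2NEt, DMF, 0 °C → rt
Reagents that add atoms: chloromethyl methyl ether (MOMCl), COCCl
Why: Williamson-type O-alkylation of the phenoxide by the reactive α-chloro ether caps the three equivalent hydroxyls statistically, and the bis-ether should be separable by chromatography from the mono- and tris-ethers, which can be recycled.

Step 2
Reactants: 2 3,5-bis(methoxymethoxy)phenol
Product: 3 [3,5-bis(methoxymethoxy)phenoxy]triisopropylsilane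
Conditions: TIPSCl, imidazole, DMF, rt
Reagents that add atoms: chlorotriisopropylsilane (TIPSCl), CC(C)[Si](Cl)(C(C)C)C(C)C
Why: Imidazole-promoted silyl ether formation should be clean on the one free phenol, and the bulky, poorly coordinating TIPS ether will not direct lithiation in the next step.

Step 3
Reactants: 3 [3,5-bis(methoxymethoxy)phenoxy]triisopropylsilane; 4 geranyl bromide [(2E)-1-bromo-3,7-dimethylocta-2,6-diene]
Product: 6 [4-geranyl-3,5-bis(methoxymethoxy)phenoxy]triisopropylsilane, via aryllithium 5 (not isolated)
Conditions: n-BuLi, THF, 0 °C; then CuI (10 mol%), 4, −78 → 0 °C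
Reagents that add atoms: none
Why: Directed ortho-metalation should occur only at the C–H flanked by the two chelating MOM ethers, and copper-catalysed SN2 allylation of the aryllithium by geranyl bromide should give the linear product with the E-alkene intact.

Step 4
Reactants: 6 [4-geranyl-3,5-bis(methoxymethoxy)phenoxy]triisopropylsilane
Product: 7 4-geranyl-3,5-bis(methoxymethoxy)phenol
Conditions: TBAF, THF, 0 °C
Reagents that add atoms: none
Why: Fluoride-driven cleavage of the aryl silyl ether (Si–F bond formation) should free the phenol without touching the MOM acetals or the alkenes.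

Step 5
Reactants: 8 acetosyringone [1-(4-hydroxy-3,5-dimethoxyphenyl)ethan-1-one]
Product: 9 1-[3,5-dimethoxy-4-(methoxymethoxy)phenyl]ethan-1-one
Conditions: MOMCl, i-Pr2NEt, CH2Cl2, 0 °C → rt
Reagents that add atoms: chloromethyl methyl ether (MOMCl), COCCl
Why: O-alkylation of the acidic para-acyl phenol with the α-chloro ether is a standard MOM protection and should proceed despite the two ortho methoxy groups.

Step 6
Reactants: 9 1-[3,5-dimethoxy-4-(methoxymethoxy)phenyl]ethan-1-one
Product: 10 ethyl 3-[3,5-dimethoxy-4-(methoxymethoxy)phenyl]-3-oxopropanoate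
Conditions: NaH, (EtO)2CO, THF, reflux; then AcOH, H2O
Reagents that add atoms: diethyl carbonate, CCOC(=O)OCC
Why: Crossed Claisen condensation of the methyl ketone enolate with diethyl carbonate is driven to completion by deprotonation of the β-keto ester formed, and the mild acetic acid quench spares the MOM ether.

Step 7
Reactants: 10 ethyl 3-[3,5-dimethoxy-4-(methoxymethoxy)phenyl]-3-oxopropanoate
Product: 11 ethyl (3R)-3-[3,5-dimethoxy-4-(methoxymethoxy)phenyl]-3-hydroxypropanoate
Conditions: H2 (10 bar), [RuCl(p-cymene)((S)-BINAP)]Cl (1 mol%), EtOH, 60 °C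
Reagents that add atoms: none
Why: In this Noyori asymmetric hydrogenation the β-keto ester chelates ruthenium through both carbonyls and the (S)-BINAP ligand directs hydride to the ketone face that gives the (R)-carbinol, while the ester, the arene and the MOM ether are inert.

Step 8
Reactants: 11 ethyl (3R)-3-[3,5-dimethoxy-4-(methoxymethoxy)phenyl]-3-hydroxypropanoate
Product: 12 (1R)-1-[3,5-dimethoxy-4-(methoxymethoxy)phenyl]propane-1,3-diol
Conditions: LiBH4, THF, 0 °C → rt
Reagents that add atoms: none
Why: Hydride reduction of the ester by LiBH4, assisted by the neighbouring alkoxide, should give the 1,3-diol without touching the carbinol stereocentre or the MOM ether.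

Step 9
Reactants: 12 (1R)-1-[3,5-dimethoxy-4-(methoxymethoxy)phenyl]propane-1,3-diol
Product: 13 (1R)-3-[(tert-butyldimethylsilyl)oxy]-1-[3,5-dimethoxy-4-(methoxymethoxy)phenyl]propan-1-ol
Conditions: TBSCl (1.05 equiv), imidazole, CH2Cl2, −10 → 0 °C
Reagents that add atoms: tert-butyldimethylsilyl chloride (TBSCl), CC(C)(C)[Si](C)(C)Cl
Why: Selective silylation should favour the unhindered primary hydroxyl over the secondary benzylic one when a bulky silyl chloride is used in slight excess at low temperature.

Step 10
Reactants: 13 (1R)-3-[(tert-butyldimethylsilyl)oxy]-1-[3,5-dimethoxy-4-(methoxymethoxy)phenyl]propan-1-ol; 7 4-geranyl-3,5-bis(methoxymethoxy)phenol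
Product: 14 tert-butyl{(3S)-3-[3,5-dimethoxy-4-(methoxymethoxy)phenyl]-3-[4-geranyl-3,5-bis(methoxymethoxy)phenoxy]propoxy}dimethylsilane
Conditions: PPh3, DIAD, toluene, 0 °C → rt
Reagents that add atoms: none
Why: In this Mitsunobu etherification the carbinol is activated as its alkoxyphosphonium ion and displaced by the phenoxide of 7 in an SN2 step with inversion, so the (R)-carbinol should become the (S)-aryl ether.

Step 11
Reactants: 14 tert-butyl{(3S)-3-[3,5-dimethoxy-4-(methoxymethoxy)phenyl]-3-[4-geranyl-3,5-bis(methoxymethoxy)phenoxy]propoxy}dimethylsilane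
Product: 15 (3S)-3-[3,5-dimethoxy-4-(methoxymethoxy)phenyl]-3-[4-geranyl-3,5-bis(methoxymethoxy)phenoxy]propan-1-ol
Conditions: TBAF, THF, 0 °C → rt
Reagents that add atoms: none
Why: Fluoride cleavage of the primary TBS ether is selective because the acetals, the aryl ethers and the alkenes do not react with TBAF and there is no acidifying group to trigger β-elimination.

Step 12
Reactants: 15 (3S)-3-[3,5-dimethoxy-4-(methoxymethoxy)phenyl]-3-[4-geranyl-3,5-bis(methoxymethoxy)phenoxy]propan-1-ol
Product: 17 (3S)-3-[3,5-dimethoxy-4-(methoxymethoxy)phenyl]-3-[4-geranyl-3,5-bis(methoxymethoxy)phenoxy]propanoic acid, via aldehyde 16 (not isolated)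
Conditions: TEMPO (20 mol%), PhI(OAc)2 (2.2 equiv), MeCN/H2O (1:1), 0 °C → rt
Reagents that add atoms: water, O
Why: TEMPO-catalysed oxoammonium oxidation with PhI(OAc)2 as terminal oxidant takes the primary alcohol to the aldehyde and its hydrate on to the acid, tolerates trisubstituted alkenes and aryl ethers, and is mildly acidic, so the base-induced β-elimination of the aryloxy group should not occur.

Step 13
Reactants: 17 (3S)-3-[3,5-dimethoxy-4-(methoxymethoxy)phenyl]-3-[4-geranyl-3,5-bis(methoxymethoxy)phenoxy]propanoic acid
Product: 19 (2S)-2-[3,5-dimethoxy-4-(methoxymethoxy)phenyl]-6-geranyl-5,7-bis(methoxymethoxy)chroman-4-one, via mixed anhydride 18 (not isolated)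
Conditions: (CF3CO)2O (1.2 equiv), CH2Cl2, −20 → 0 °C; then cold aqueous NaHCO3
Reagents that add atoms: none
Why: Trifluoroacetic anhydride converts the acid into the acyl trifluoroacetate 18, which, helped by the trifluoroacetic acid released, ionises towards the acylium ion; a ring A carbon next to the ether oxygen (also ortho to one MOM ether and para to the other, hence the most nucleophilic site in the molecule) attacks it and the Wheland intermediate loses a proton to give the aryl ketone. The closest known reaction type is the anhydride-mediated intramolecular Friedel–Crafts acylation of 3-aryloxypropanoic acids to chroman-4-ones. Ring C closes in a six-membered mode that is exo with respect to the acyl C=O (6-exo-trig at the anhydride carbonyl, 6-exo-dig if the free acylium ion is involved), the attacked arene bond C4a–C8a lying inside the new ring. No stereocentre is formed, and the existing C2 centre takes no part in bond making and should be preserved because the medium is metal-free, cold and only weakly acidic and because O4', twisted out of conjugation by its two methoxy neighbours, gives a benzylic cation little help. The only regiochemical question, C6 versus C8 for the geranyl group, is answered by the substrate itself: the geranyl carbon is blocked and the two open ortho carbons are interconverted by rotation about the O1–C8a bond, so both lead to 19. Chemoselectivity over the geranyl alkenes and over trifluoroacetylation of ring A rests on the six-membered intramolecular transition state, the small excess of anhydride and the cold bicarbonate quench, and loss of the peri MOM group at O5 would be harmless because step 14 removes it anyway.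

Step 14
Reactants: 19 (2S)-2-[3,5-dimethoxy-4-(methoxymethoxy)phenyl]-6-geranyl-5,7-bis(methoxymethoxy)chroman-4-one
Product: 20 (2S)-6-geranyl-5,7-dihydroxy-2-(4-hydroxy-3,5-dimethoxyphenyl)chroman-4-one (CNP0372687.1)
Conditions: HCl (3 M aqueous), MeOH, 40 °C
Reagents that add atoms: none
Why: Acid-catalysed acetal exchange with methanol should remove all three aryl MOM ethers under conditions commonly tolerated by prenyl-type side chains, and the C2 stereocentre, which epimerises through base-mediated ring opening to the chalcone, should hold in mild acid.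

Compound list
1 | phloroglucinol (benzene-1,3,5-triol) | Oc1cc(O)cc(O)c1 | starting material
2 | 3,5-bis(methoxymethoxy)phenol | COCOc1cc(O)cc(OCOC)c1 | intermediate
3 | [3,5-bis(methoxymethoxy)phenoxy]triisopropylsilane | COCOc1cc(O[Si](C(C)C)(C(C)C)C(C)C)cc(OCOC)c1 | intermediate
4 | geranyl bromide, (2E)-1-bromo-3,7-dimethylocta-2,6-diene | BrC/C=C(\C)CCC=C(C)C | starting material
5 | [2,6-bis(methoxymethoxy)-4-(triisopropylsilyloxy)phenyl]lithium (formed in the flask) | [Li]c1c(OCOC)cc(O[Si](C(C)C)(C(C)C)C(C)C)cc1OCOC | intermediate
6 | [4-geranyl-3,5-bis(methoxymethoxy)phenoxy]triisopropylsilane | COCOc1cc(O[Si](C(C)C)(C(C)C)C(C)C)cc(OCOC)c1C/C=C(\C)CCC=C(C)C | intermediate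
7 | 4-geranyl-3,5-bis(methoxymethoxy)phenol | COCOc1cc(O)cc(OCOC)c1C/C=C(\C)CCC=C(C)C | intermediate
8 | acetosyringone, 1-(4-hydroxy-3,5-dimethoxyphenyl)ethan-1-one | COc1cc(C(C)=O)cc(OC)c1O | starting material
9 | 1-[3,5-dimethoxy-4-(methoxymethoxy)phenyl]ethan-1-one | COCOc1c(OC)cc(C(C)=O)cc1OC | intermediate
10 | ethyl 3-[3,5-dimethoxy-4-(methoxymethoxy)phenyl]-3-oxopropanoate | CCOC(=O)CC(=O)c1cc(OC)c(OCOC)c(OC)c1 | intermediate
11 | ethyl (3R)-3-[3,5-dimethoxy-4-(methoxymethoxy)phenyl]-3-hydroxypropanoate | CCOC(=O)C[C@@H](O)c1cc(OC)c(OCOC)c(OC)c1 | intermediate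
12 | (1R)-1-[3,5-dimethoxy-4-(methoxymethoxy)phenyl]propane-1,3-diol | OCC[C@@H](O)c1cc(OC)c(OCOC)c(OC)c1 | intermediate
13 | (1R)-3-[(tert-butyldimethylsilyl)oxy]-1-[3,5-dimethoxy-4-(methoxymethoxy)phenyl]propan-1-ol | CC(C)(C)[Si](C)(C)OCC[C@@H](O)c1cc(OC)c(OCOC)c(OC)c1 | intermediate
14 | tert-butyl{(3S)-3-[3,5-dimethoxy-4-(methoxymethoxy)phenyl]-3-[4-geranyl-3,5-bis(methoxymethoxy)phenoxy]propoxy}dimethylsilane | CC(C)(C)[Si](C)(C)OCC[C@H](Oc1cc(OCOC)c(C/C=C(\C)CCC=C(C)C)c(OCOC)c1)c1cc(OC)c(OCOC)c(OC)c1 | intermediate
15 | (3S)-3-[3,5-dimethoxy-4-(methoxymethoxy)phenyl]-3-[4-geranyl-3,5-bis(methoxymethoxy)phenoxy]propan-1-ol | OCC[C@H](Oc1cc(OCOC)c(C/C=C(\C)CCC=C(C)C)c(OCOC)c1)c1cc(OC)c(OCOC)c(OC)c1 | intermediate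
16 | (3S)-3-[3,5-dimethoxy-4-(methoxymethoxy)phenyl]-3-[4-geranyl-3,5-bis(methoxymethoxy)phenoxy]propanal (formed in the flask) | O=CC[C@H](Oc1cc(OCOC)c(C/C=C(\C)CCC=C(C)C)c(OCOC)c1)c1cc(OC)c(OCOC)c(OC)c1 | intermediate
17 | (3S)-3-[3,5-dimethoxy-4-(methoxymethoxy)phenyl]-3-[4-geranyl-3,5-bis(methoxymethoxy)phenoxy]propanoic acid | OC(=O)C[C@H](Oc1cc(OCOC)c(C/C=C(\C)CCC=C(C)C)c(OCOC)c1)c1cc(OC)c(OCOC)c(OC)c1 | intermediate
18 | mixed anhydride of acid 17 and trifluoroacetic acid, (3S) (formed in the flask) | O=C(OC(=O)C(F)(F)F)C[C@H](Oc1cc(OCOC)c(C/C=C(\C)CCC=C(C)C)c(OCOC)c1)c1cc(OC)c(OCOC)c(OC)c1 | intermediate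
19 | (2S)-2-[3,5-dimethoxy-4-(methoxymethoxy)phenyl]-6-geranyl-5,7-bis(methoxymethoxy)chroman-4-one | COCOc1c(OC)cc([C@@H]2CC(=O)c3c(cc(OCOC)c(C/C=C(\C)CCC=C(C)C)c3OCOC)O2)cc1OC | intermediate
20 | (2S)-6-geranyl-5,7-dihydroxy-2-(4-hydroxy-3,5-dimethoxyphenyl)chroman-4-one | COc1cc([C@@H]2CC(=O)c3c(cc(O)c(C/C=C(\C)CCC=C(C)C)c3O)O2)cc(OC)c1O | target

Total step count: 14. Longest linear sequence: 10 steps (steps 5 to 14, from 8 to 20); the phenol branch (steps 1 to 4) joins at step 10.

Steps most likely to fail

Step 13. The acid released on activation may strip MOM groups or protonate the geranyl alkenes before ring closure is complete. Surplus anhydride may trifluoroacetylate ring A. The benzylic C2–O1 bond may ionise, with loss of configuration or elimination to a cinnamic acid. The fallback sets out from acid 17 and replaces the acid-generating anhydride by a pre-formed acyl halide that is ionised by halide abstraction in a proton-free, base-buffered medium. Treatment of 17 with 1-chloro-N,N,2-trimethylprop-1-en-1-amine in CH2Cl2 at 0 °C should give, under neutral conditions, (3S)-3-[3,5-dimethoxy-4-(methoxymethoxy)phenyl]-3-[4-geranyl-3,5-bis(methoxymethoxy)phenoxy]propanoyl chloride F1. Chloride abstraction with AgOSO2CF3 in the presence of 2,6-di-tert-butyl-4-methylpyridine in CH2Cl2 at −78 °C should generate the acyl triflate, which acylates ring A while the hindered base traps every proton. This returns to the route at chromanone 19.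

Step 10. The alkoxyphosphonium intermediate may eliminate to the styrene or ionise, which would erode the inversion. The very electron-rich phenoxide may also be alkylated on carbon. The fallback sets out from hydroxy ester 11 and makes the same C2–O1 bond by opening a strained lactone instead of by redox condensation. Hydrolysis with LiOH in THF/H2O should give (3R)-3-[3,5-dimethoxy-4-(methoxymethoxy)phenyl]-3-hydroxypropanoic acid F2. Lactonisation through carboxyl activation with benzenesulfonyl chloride in pyridine at 0 °C leaves the carbinol C–O bond untouched and should give (4R)-4-[3,5-dimethoxy-4-(methoxymethoxy)phenyl]oxetan-2-one F3, which would be kept cold to avoid decarboxylation. The sodium salt of phenol 7 (NaH, THF/DMF, 0 °C) should then open the lactone at the benzylic carbon by alkyl–oxygen cleavage with inversion, a known mode of reaction between phenoxides and β-lactones. This delivers acid 17 directly, where the fallback rejoins the route, and bypasses steps 8, 9, 11 and 12.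

Step 14. A freed hydroxyl at C5 or C7, or methanol, may add to the protonated geranyl alkenes and give chroman-type by-products. Slow cleavage of the last acetal may call for heating that starts to open ring C. The fallback sets out from 19 and exchanges protic acid for a buffered silyl triflate. TMSOTf with 2,2'-bipyridyl in CH2Cl2 at 0 °C should convert each aryl MOM ether into the aryl silyl ether without free acid, giving (2S)-2-[3,5-dimethoxy-4-(trimethylsilyloxy)phenyl]-6-geranyl-5,7-bis(trimethylsilyloxy)chroman-4-one F4. Its silyl ethers should hydrolyse on addition of water at neutral pH, returning to the route at target 20.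

Further compounds
F1 | step 13 | (3S)-3-[3,5-dimethoxy-4-(methoxymethoxy)phenyl]-3-[4-geranyl-3,5-bis(methoxymethoxy)phenoxy]propanoyl chloride | ClC(=O)C[C@H](Oc1cc(OCOC)c(C/C=C(\C)CCC=C(C)C)c(OCOC)c1)c1cc(OC)c(OCOC)c(OC)c1
F2 | step 10 | (3R)-3-[3,5-dimethoxy-4-(methoxymethoxy)phenyl]-3-hydroxypropanoic acid | OC(=O)C[C@@H](O)c1cc(OC)c(OCOC)c(OC)c1
F3 | step 10 | (4R)-4-[3,5-dimethoxy-4-(methoxymethoxy)phenyl]oxetan-2-one | O=C1C[C@H](c2cc(OC)c(OCOC)c(OC)c2)O1
F4 | step 14 | (2S)-2-[3,5-dimethoxy-4-(trimethylsilyloxy)phenyl]-6-geranyl-5,7-bis(trimethylsilyloxy)chroman-4-one | COc1cc([C@@H]2CC(=O)c3c(cc(O[Si](C)(C)C)c(C/C=C(\C)CCC=C(C)C)c3O[Si](C)(C)C)O2)cc(OC)c1O[Si](C)(C)C
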